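The earlier runs and the new flask were computed on assumed constants; noise was put on by code.

In the cedar run target stands at 51% by 0.200 h and then falls away, so I reckon with the fraction of target left, not with what is made.

| flask | starting material | partner | remark | time |
|---|---|---|---|---|
| cedar | 0.050 M | 0.20 M | run made earlier |  |
| oak | 0.075 M | 0.20 M | run made earlier |  |
| alder | 0.10 M | 0.10 M | run made earlier |  |
| flask | 0.10 M | 0.200 M |  | 8.0 h |

| run | time / h | target / % |
|---|---|---|
| cedar | 0.0833 | 35 |
| cedar | 0.200 | 51 |
| cedar | 0.500 | 50 |
| cedar | 1.33 | 35 |
| cedar | 3.00 | 10 |
| cedar | 8.00 | 2 |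
| oak | 0.0833 | 34 |
| oak | 0.200 | 51 |
| oak | 0.500 | 48 |
| oak | 1.33 | 31 |
| oak | 3.00 | 15 |
| oak | 8.00 | 1 |
| alder | 0.0833 | 22 |
| alder | 0.250 | 31 |
| alder | 0.833 | 23 |
| alder | 2.50 | 10 |
| alder | 8.00 | 2 |

(readings scatter by 2 percentage points)

- percent here means starting material units held: one side product counts as two
- the earlier runs were read with a standard deviation of 2 percentage points
- steps thought possible: starting material + partner -> isomer of the product; partner -> decomposed reagent; starting material + partner -> second isomer; starting material + target -> side product; starting material + partner <-> target

* time up to 8.0 h at which target stands highest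
* the amount of target, in percent of the starting material charged, at that time
* the first time at which target reaches 14%, in the same percent, in min

1. The rise comes first. Cedar holds 35% at 0.0833 h, and taking the gap to its peak reading as a fraction left gives a rate of 13.9 h⁻¹.

2. The plateau comes next: cedar still reads 50% at 0.500 h, and oak reads 48%.

3. The fade follows. Pooling cedar and oak, the fraction of target left from 1.33 h to 3.00 h is 37.9%. That gives the fade constant, the loss of target per hour if that loss is taken as first-order, of 0.581 h⁻¹, a reading with the scatter of 2 percentage points in it. Alder, with 0.10 M of partner, reads 0.500 h⁻¹.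

4. At 8.00 h the cedar and oak readings of 2% and 1% lie within that scatter of each other.

The rise is faster than the fade, so I expect the flask to peak early, at a height somewhere between the alder reading of 31% and the oak reading of 51%. After that I expect its target to halve every 1.19 h.

The forecast gives 0.35 h, 47% and 1.5 min, on the ground that target “forms fast and then fades”.

The flask gives 0.334 h, 47.5% and 1.41 min.

    starting material + partner → isomer of the product (k = 0.100 M⁻¹ min⁻¹)
    partner → decomposed reagent (k = 0.0250 min⁻¹)
    starting material + partner → second isomer (k = 0.180 M⁻¹ min⁻¹)
    starting material + target → side product (k = 0.0530 M⁻¹ min⁻¹)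
    starting material + partner ⇌ target (K = 35.0 M⁻¹, k = 0.610 M⁻¹ min⁻¹)

From that peak the fade constant leaves 5.65% at 4.00 h, and the flask holds 5.27%. The neighbouring flask with 0.50 M of partner peaks higher than the flask, at 60.7%. Its peak time is not at hand, so I count the fade over the whole 8.00 h, which leaves 0.582%. That neighbouring flask holds 0.484% of target at 8.00 h.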